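Numbering: chromene O1, C2, C3, C4, C4a, C5–C8, C8a; ring A = chromene benzene ring, ring B = 4-hydroxyphenyl, ring C = pyran. After removal of the phenol protecting groups, both unsubstituted CH=CH units are cut in one operation. These are C3=C4 of ring C (ring-closing metathesis) and Cα=Cβ of the enone (cross metathesis), which leaves an open triene on ring A and 4-acetoxystyrene (ring B).
Enabling feature: C3 and C4 carry only H, C4 sits on C4a ortho to the ether carbon C8a, and C3 sits on the fully substituted C2. Two terminal vinyl groups therefore form a 1,7-diene across O1 that can only close to the six-membered ring, and the enone CH=CH is likewise open to an acryloyl group at C6.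
Further cuts: C6–C(=O) (aryllithium plus acrylic Weinreb amide), the side-chain tertiary C–OH (epoxidation and hydride opening of the linalyl olefin), C4=CH2 (Wittig), and O1–C8a (SNAr on a fluoroarene whose aldehyde is both the activator and the future C4).
Forward order: ring A is bought and dressed (MOM, Br, CHO), the C10 unit is joined through O1, and the tail is hydrated. The acryloyl group is then attached, ring C closes and ring B is coupled in one flask, and one acid step frees the three phenols.
Stereochemistry: C2, C3, the 2-methyl group and the whole side chain are the intact skeleton of (S)-(+)-linalool. Its carbinol C–O bond is never broken, so C2 stays S, and the E enone comes from the reversible cross metathesis.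

Key step: step 9

Assumption: 2-fluorobenzene-1,4-diol and (S)-(+)-linalool (coriandrol) of high enantiomeric purity are taken as catalogue chemicals.

Step 1
Reactants: 1 2-fluorobenzene-1,4-diol
Product: 2 2-fluoro-1,4-bis(methoxymethoxy)benzene
Conditions: NaH (2.4 equiv), MOMCl (2.4 equiv), DMF, 0 °C to rt
Reagents that add atoms: chloromethyl methyl ether (MOMCl), COCCl
Why: Williamson-type O-alkylation of the bis-phenoxide installs acetal protecting groups that survive bases, organolithiums, hydride, peracid and ruthenium alkylidenes, support the later metalations and leave in one mild acid step.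

Step 2
Reactants: 2 2-fluoro-1,4-bis(methoxymethoxy)benzene
Product: 3 1-bromo-4-fluoro-2,5-bis(methoxymethoxy)benzene
Conditions: NBS (1.05 equiv), MeCN, 0 °C to rt, dark
Reagents that add atoms: N-bromosuccinimide (NBS), O=C1CCC(=O)N1Br
Why: Electrophilic aromatic bromination should go para to fluorine and ortho to a MOM ether, because fluorine favours its para and disfavours its meta position and the site between F and OMOM is crowded, as is known for substitution of the corresponding dimethyl ether.

Step 3
Reactants: 3 1-bromo-4-fluoro-2,5-bis(methoxymethoxy)benzene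
Product: 5 3-bromo-6-fluoro-2,5-bis(methoxymethoxy)benzaldehyde, via aryllithium 4 (not isolated)
Conditions: LiN(iPr)2 (1.1 equiv), THF, −78 °C; DMF (2 equiv), −78 °C; AcOH quench
Reagents that add atoms: N,N-dimethylformamide (DMF), CN(C)C=O
Why: Directed ortho-metalation with a lithium amide (deprotonation, not halogen exchange) should take the proton flanked by F and OMOM, the most acidic one on the ring, and formylation with DMF at low temperature comes before any loss of LiF.

Step 4
Reactants: 5 3-bromo-6-fluoro-2,5-bis(methoxymethoxy)benzaldehyde; 6 (S)-(+)-linalool, (3S)-3,7-dimethylocta-1,6-dien-3-ol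
Product: 8 3-bromo-6-{[(3S)-3,7-dimethylocta-1,6-dien-3-yl]oxy}-2,5-bis(methoxymethoxy)benzaldehyde, via potassium linaloolate 7 (not isolated)
Conditions: 6 (1.2 equiv), KN(SiMe3)2 (1.15 equiv), THF, 0 °C; then 5, 0 to 40 °C
Reagents that add atoms: none
Why: Nucleophilic aromatic substitution (addition-elimination) of fluoride by the tertiary potassium alkoxide is activated by the ortho formyl group and the para bromine; only the O–H bond of linalool is broken, so the carbinol carbon keeps its S configuration, and an aromatic Claisen rearrangement of the product has no outlet because both ortho positions and the para position are substituted.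

Step 5
Reactants: 8 3-bromo-6-{[(3S)-3,7-dimethylocta-1,6-dien-3-yl]oxy}-2,5-bis(methoxymethoxy)benzaldehyde
Product: 9 1-bromo-4-{[(3S)-3,7-dimethylocta-1,6-dien-3-yl]oxy}-3-ethenyl-2,5-bis(methoxymethoxy)benzene
Conditions: MePPh3Br (1.5 equiv), KOtBu (1.4 equiv), THF, 0 °C; then 8, 0 °C to rt
Reagents that add atoms: methyltriphenylphosphonium bromide, C[P+](c1ccccc1)(c1ccccc1)c1ccccc1.[Br-]
Why: Wittig methylenation with the small unstabilised ylide converts even 2,6-disubstituted benzaldehydes into styrenes and touches none of the other groups.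

Step 6
Reactants: 9 1-bromo-4-{[(3S)-3,7-dimethylocta-1,6-dien-3-yl]oxy}-3-ethenyl-2,5-bis(methoxymethoxy)benzene
Product: 10 1-bromo-4-{[(3S)-5-(3,3-dimethyloxiran-2-yl)-3-methylpent-1-en-3-yl]oxy}-3-ethenyl-2,5-bis(methoxymethoxy)benzene (both epimers at the oxirane carbon)
Conditions: mCPBA (1.05 equiv), CH2Cl2, −10 to 0 °C
Reagents that add atoms: 3-chloroperoxybenzoic acid (mCPBA), O=C(OO)c1cccc(Cl)c1
Why: Prilezhaev epoxidation follows olefin nucleophilicity, so one equivalent of peracid should pick the trisubstituted tail olefin over the twisted styrene and the oxygen-deactivated vinyl group; the new oxirane stereocentre is not controlled and is erased in step 7.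

Step 7
Reactants: 10 1-bromo-4-{[(3S)-5-(3,3-dimethyloxiran-2-yl)-3-methylpent-1-en-3-yl]oxy}-3-ethenyl-2,5-bis(methoxymethoxy)benzene
Product: 11 (6S)-6-[4-bromo-2-ethenyl-3,6-bis(methoxymethoxy)phenoxy]-2,6-dimethyloct-7-en-2-ol
Conditions: LiAlH4 (1 equiv), Et2O, 0 °C to rt; aqueous work-up
Reagents that add atoms: none
Why: SN2-type hydride opening of the trisubstituted epoxide at its less substituted carbon gives the tertiary alcohol (net Markovnikov hydration), as is known for 6,7-epoxides of linalool and geraniol derivatives, while aryl bromide, MOM ethers and olefins should be inert at this temperature.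

Step 8
Reactants: 11 (6S)-6-[4-bromo-2-ethenyl-3,6-bis(methoxymethoxy)phenoxy]-2,6-dimethyloct-7-en-2-ol; 12 N-methoxy-N-methylacrylamide
Product: 14 1-[3-ethenyl-4-{[(3S)-7-hydroxy-3,7-dimethyloct-1-en-3-yl]oxy}-2,5-bis(methoxymethoxy)phenyl]prop-2-en-1-one, via dilithio species 13 (not isolated)
Conditions: n-BuLi (2.1 equiv), THF, −78 °C; 12 (1.5 equiv), −78 °C; AcOH quench at −78 °C; product kept cold over BHT
Reagents that add atoms: none
Why: After deprotonation of the alcohol, bromine-lithium exchange next to the MOM ether gives the aryllithium, whose 1,2-addition to the Weinreb amide stops at the chelated tetrahedral adduct and releases the vinyl ketone only on the cold acidic quench, which also keeps the freed amine protonated and away from the enone.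

Step 9
Reactants: 14 1-[3-ethenyl-4-{[(3S)-7-hydroxy-3,7-dimethyloct-1-en-3-yl]oxy}-2,5-bis(methoxymethoxy)phenyl]prop-2-en-1-one; 15 4-acetoxystyrene
Product: 17 4-{(1E)-3-[(2S)-2-(4-hydroxy-4-methylpentyl)-5,8-bis(methoxymethoxy)-2-methyl-2H-chromen-6-yl]-3-oxoprop-1-en-1-yl}phenyl acetate, via chromenyl vinyl ketone 16 (not isolated)
Conditions: second-generation Hoveyda-Grubbs catalyst RuCl2(H2IMes)(=CH-C6H4-2-OiPr) (5 mol %), CH2Cl2 (0.01 M), 40 °C, Ar sparge; then 15 (4 equiv), further catalyst (5 mol %), 40 °C
Reagents that add atoms: none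
Why: The ruthenium alkylidene loads onto one terminal vinyl group of 14, adds across the other to a ruthenacyclobutane and cycloreverts with loss of ethylene to form C3=C4, after which the same catalyst turns 15 into its benzylidene, which adds to the acryloyl group of 16 and cycloreverts to the enone and a second ethylene. The closest known reactions are the ring-closing metathesis of 2-vinylaryl allyl ethers to 2H-chromenes and the cross metathesis of styrenes with vinyl ketones, run here one after the other in one flask. Ring C closes as a six-membered ring from the 1,7-diene CH2=C4H-C4a=C8a-O1-C2-C3H=CH2, favoured by the geminal substitution at C2 and by the ortho placement of both arms on ring A. No stereocentre is created and none of the four bonds at C2 is broken, so the S configuration brought in by linalool is kept, C3=C4 is Z by ring constraint and the enone is E because the reversible cross metathesis settles on the more stable isomer. Ring closure has to outrun intermolecular coupling of the two hindered vinyl groups, which high dilution and the delayed addition of 15 secure, while the electron-poor acryloyl group stays idle because it self-couples slowly and reacts only with an electron-rich alkylidene. The vinyl group at C2 has no rival partner because the tail olefin was hydrated in steps 6 and 7 (a linalyl chain would close to a cyclopentene with loss of isobutene), and the finished C3=C4 bond, shielded by C2 and the C5 MOM ether, should not reopen.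

Step 10
Reactants: 17 4-{(1E)-3-[(2S)-2-(4-hydroxy-4-methylpentyl)-5,8-bis(methoxymethoxy)-2-methyl-2H-chromen-6-yl]-3-oxoprop-1-en-1-yl}phenyl acetate
Product: 18 (2E)-1-[(2S)-5,8-dihydroxy-2-(4-hydroxy-4-methylpentyl)-2-methyl-2H-chromen-6-yl]-3-(4-hydroxyphenyl)prop-2-en-1-one
Conditions: 3 M aq HCl, MeOH (degassed), 35 °C, Ar
Reagents that add atoms: none
Why: Acid-catalysed acetal exchange of the two aryl MOM ethers and acid-catalysed transesterification of the aryl acetate run together in methanol, as practised on MOM-protected pyranochalcones, and the low temperature and exclusion of air are meant to spare the C2–O1 bond, the tertiary alcohol, the 2'-hydroxychalcone and the hydroquinone.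

Compound list
1 | 2-fluorobenzene-1,4-diol | Oc1ccc(O)c(F)c1 | starting material
2 | 2-fluoro-1,4-bis(methoxymethoxy)benzene | COCOc1ccc(OCOC)c(F)c1 | intermediate
3 | 1-bromo-4-fluoro-2,5-bis(methoxymethoxy)benzene | COCOc1cc(Br)c(OCOC)cc1F | intermediate
4 | [3-bromo-6-fluoro-2,5-bis(methoxymethoxy)phenyl]lithium | COCOc1cc(Br)c(OCOC)c([Li])c1F | intermediate
5 | 3-bromo-6-fluoro-2,5-bis(methoxymethoxy)benzaldehyde | COCOc1cc(Br)c(OCOC)c(C=O)c1F | intermediate
6 | (S)-(+)-linalool, (3S)-3,7-dimethylocta-1,6-dien-3-ol | CC(C)=CCC[C@@](C)(C=C)O | starting material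
7 | potassium (3S)-3,7-dimethylocta-1,6-dien-3-olate | CC(C)=CCC[C@@](C)(C=C)[O-].[K+] | intermediate
8 | 3-bromo-6-{[(3S)-3,7-dimethylocta-1,6-dien-3-yl]oxy}-2,5-bis(methoxymethoxy)benzaldehyde | CC(C)=CCC[C@@](C)(C=C)Oc1c(C=O)c(OCOC)c(Br)cc1OCOC | intermediate
9 | 1-bromo-4-{[(3S)-3,7-dimethylocta-1,6-dien-3-yl]oxy}-3-ethenyl-2,5-bis(methoxymethoxy)benzene | CC(C)=CCC[C@@](C)(C=C)Oc1c(C=C)c(OCOC)c(Br)cc1OCOC | intermediate
10 | 1-bromo-4-{[(3S)-5-(3,3-dimethyloxiran-2-yl)-3-methylpent-1-en-3-yl]oxy}-3-ethenyl-2,5-bis(methoxymethoxy)benzene, both oxirane epimers | CC1(C)OC1CC[C@@](C)(C=C)Oc1c(C=C)c(OCOC)c(Br)cc1OCOC | intermediate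
11 | (6S)-6-[4-bromo-2-ethenyl-3,6-bis(methoxymethoxy)phenoxy]-2,6-dimethyloct-7-en-2-ol | CC(C)(O)CCC[C@@](C)(C=C)Oc1c(C=C)c(OCOC)c(Br)cc1OCOC | intermediate
12 | N-methoxy-N-methylacrylamide | C=CC(=O)N(C)OC | starting material
13 | lithium alkoxide and aryllithium derived from 11 (dilithio species) | CC(C)(O[Li])CCC[C@@](C)(C=C)Oc1c(C=C)c(OCOC)c([Li])cc1OCOC | intermediate
14 | 1-[3-ethenyl-4-{[(3S)-7-hydroxy-3,7-dimethyloct-1-en-3-yl]oxy}-2,5-bis(methoxymethoxy)phenyl]prop-2-en-1-one | CC(C)(O)CCC[C@@](C)(C=C)Oc1c(C=C)c(OCOC)c(C(=O)C=C)cc1OCOC | intermediate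
15 | 4-acetoxystyrene | CC(=O)Oc1ccc(C=C)cc1 | starting material
16 | 1-[(2S)-2-(4-hydroxy-4-methylpentyl)-5,8-bis(methoxymethoxy)-2-methyl-2H-chromen-6-yl]prop-2-en-1-one | CC(C)(O)CCC[C@@]1(C)C=Cc2c(OCOC)c(C(=O)C=C)cc(OCOC)c2O1 | intermediate
17 | 4-{(1E)-3-[(2S)-2-(4-hydroxy-4-methylpentyl)-5,8-bis(methoxymethoxy)-2-methyl-2H-chromen-6-yl]-3-oxoprop-1-en-1-yl}phenyl acetate | CC(C)(O)CCC[C@@]1(C)C=Cc2c(OCOC)c(C(=O)/C=C/c3ccc(OC(C)=O)cc3)cc(OCOC)c2O1 | intermediate
18 | (2E)-1-[(2S)-5,8-dihydroxy-2-(4-hydroxy-4-methylpentyl)-2-methyl-2H-chromen-6-yl]-3-(4-hydroxyphenyl)prop-2-en-1-one | CC(C)(O)CCC[C@@]1(C)C=Cc2c(O)c(C(=O)/C=C/c3ccc(O)cc3)cc(O)c2O1 | target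

Total steps: 10. Longest linear sequence: 10 steps (1 to 18).

Steps most likely to fail

**First, step 4.**
- What may go wrong: the hindered tertiary alkoxide may add too slowly to a C–F carbon that is flanked on both sides and sits on a ring with two donor ethers. Reversible attack at the formyl group and slow decomposition could then take over.
- Fallback: it sets out from 5 and takes the stereocentre from a catalyst instead of the chiral pool.
- The small nucleophile hydroxide (KOH, DMSO/H2O, 60 °C, then acidification) should replace fluoride to give 3-bromo-6-hydroxy-2,5-bis(methoxymethoxy)benzaldehyde F1.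
- F1 is then O-allylated with geranyl methyl carbonate F2 (from geraniol and methyl chloroformate). This is an asymmetric allylic etherification of the Tsuji-Trost type with zerovalent palladium (Pd2(dba)3·CHCl3, C2-symmetric DACH-phenyl bisphosphine ligand, CH2Cl2, low temperature).
- Phenols are known to attack the more substituted terminus of such 3,3-disubstituted π-allyl complexes.
- The ligand antipode is selected for the S ether, and neryl in place of geranyl carbonate inverts the sense with the same ligand.
- The fallback comes back to the route at 8.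

**Second, step 9.**
- What may go wrong: the ring closure is closely precedented, but the cross metathesis may stall. Possible causes are oligomerisation of the vinyl ketone, decay of the catalyst before the acryloyl group has turned over, or diversion of 15 into its stilbene.
- Fallback: it sets out from 11 and brings in ring B with the enone already made, so that metathesis only has to close ring C.
- A Horner-Wadsworth-Emmons reaction of 4-(methoxymethoxy)benzaldehyde with diethyl [2-(methoxy(methyl)amino)-2-oxoethyl]phosphonate (NaH, THF) should give (2E)-N-methoxy-3-[4-(methoxymethoxy)phenyl]-N-methylprop-2-enamide F3.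
- Dilithiation of 11 to 13 as in step 8 and acylation with F3 should give the MOM-protected open-chain chalcone triene F4.
- Second-generation Grubbs catalyst RuCl2(PCy3)(H2IMes)(=CHPh) in dilute CH2Cl2 at 40 °C should close it to the tris-MOM chromenyl chalcone F5.
- The conditions of step 10 then lead back to the route at 18.

**Third, step 8.**
- What may go wrong: conjugate addition of the liberated N,O-dimethylhydroxylamine or of the aryllithium to the acrylic unit, and polymerisation during isolation, may erode the vinyl ketone.
- Fallback: it sets out from 11 and replaces acyl substitution by carbonyl addition and oxidation.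
- Species 13 is trapped with acrolein at −78 °C to give the aryl vinyl carbinol F6 (both carbinol epimers).
- This allylic and benzylic alcohol is oxidised with MnO2 in CH2Cl2 shortly before use.
- The fallback comes back to the route at 14.

Further compounds
F1 | step 4 | 3-bromo-6-hydroxy-2,5-bis(methoxymethoxy)benzaldehyde | COCOc1cc(Br)c(OCOC)c(C=O)c1O
F2 | step 4 | geranyl methyl carbonate, (2E)-3,7-dimethylocta-2,6-dien-1-yl methyl carbonate | COC(=O)OC/C=C(\C)CCC=C(C)C
F3 | step 9 | (2E)-N-methoxy-3-[4-(methoxymethoxy)phenyl]-N-methylprop-2-enamide | COCOc1ccc(/C=C/C(=O)N(C)OC)cc1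
F4 | step 9 | (2E)-1-[3-ethenyl-4-{[(3S)-7-hydroxy-3,7-dimethyloct-1-en-3-yl]oxy}-2,5-bis(methoxymethoxy)phenyl]-3-[4-(methoxymethoxy)phenyl]prop-2-en-1-one | CC(C)(O)CCC[C@@](C)(C=C)Oc1c(C=C)c(OCOC)c(C(=O)/C=C/c2ccc(OCOC)cc2)cc1OCOC
F5 | step 9 | (2E)-1-[(2S)-2-(4-hydroxy-4-methylpentyl)-5,8-bis(methoxymethoxy)-2-methyl-2H-chromen-6-yl]-3-[4-(methoxymethoxy)phenyl]prop-2-en-1-one | CC(C)(O)CCC[C@@]1(C)C=Cc2c(OCOC)c(C(=O)/C=C/c3ccc(OCOC)cc3)cc(OCOC)c2O1
F6 | step 8 | 1-[3-ethenyl-4-{[(3S)-7-hydroxy-3,7-dimethyloct-1-en-3-yl]oxy}-2,5-bis(methoxymethoxy)phenyl]prop-2-en-1-ol, both carbinol epimers | CC(C)(O)CCC[C@@](C)(C=C)Oc1c(C=C)c(OCOC)c(C(O)C=C)cc1OCOC
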